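**Retrosynthetic overview**

1. The hydroxyquinone is unmasked last, by Teuber oxidation of a 2‑substituted 4‑chloro‑orcinol after one global removal of three MOM groups.
2. The C2 and C3 methyl groups come from a tandem cuprate conjugate methylation / enolate C‑methylation of a 3‑substituted (S)‑4‑methylcyclohex‑2‑enone, relayed from C4.
3. The ring–CH2–CH(OH) bond and the carbinol centre come from an aminocatalytic vinylogous aldol addition (new) of (S)‑3,4‑dimethylcyclohex‑2‑enone to an (E)‑4‑aryl‑2‑methylbut‑2‑enal.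
4. The enone comes from organocatalytic asymmetric olefin isomerisation of the Birch‑derived β,γ‑enone of 3,4‑dimethylanisole (first stereocentre). The enal comes from orcinol by chlorination, MOM protection, ortho‑lithiation/allylation and cross‑metathesis with methacrolein.
5. Rings: none is closed. The carbocycle is the reduced anisole ring (made first); the quinone is the oxidised orcinol ring (made last).

Assumption: for the two cinchona aminocatalysts (steps 2 and 7) the pseudo‑enantiomer (quinine or quinidine series) that gives the drawn configuration is meant; which one that is must be fixed by a first experiment.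

Ar = 3‑chloro‑2,6‑bis(methoxymethoxy)‑4‑methylphenyl.

**Route**

Step 1
Reactants: 1 3,4‑dimethylanisole
Product: 3 3,4‑dimethylcyclohex‑3‑en‑1‑one, via Birch diene 2 (not isolated)
Conditions: Li, t‑BuOH, NH3(l)/THF, −78 → −33 °C; NH3 off; then (CO2H)2, MeOH/H2O, 20 °C
Reagents that add atoms: water, SMILES O
Why: Birch reduction leaves the methoxy and both methyl groups on sp2 carbons (2,5‑dihydroanisole), and mild enol‑ether hydrolysis with oxalic acid gives the β,γ‑unsaturated ketone without conjugation.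

Step 2
Reactants: 3 3,4‑dimethylcyclohex‑3‑en‑1‑one
Product: 4 (4S)‑3,4‑dimethylcyclohex‑2‑en‑1‑one
Conditions: 9‑amino‑9‑deoxy‑epi‑cinchona primary amine (10 mol %), 2‑FC6H4CO2H (20 mol %), toluene, −20 °C
Reagents that add atoms: none
Why: Organocatalytic enantioselective olefin isomerisation (cooperative iminium–base catalysis): the primary amine turns 3 into an achiral endocyclic dienamine and the protonated quinuclidine of the catalyst delivers a proton to one face of C4 (γ‑protonation), so hydrolysis gives the conjugated enone with C4 set as S.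

Step 3
Reactants: 5 orcinol
Product: 6 4‑chloro‑5‑methylbenzene‑1,3‑diol
Conditions: SO2Cl2 (1.05 equiv), Et2O, 0 → 20 °C
Reagents that add atoms: sulfuryl chloride, SMILES ClS(Cl)(=O)=O
Why: Electrophilic aromatic chlorination: the position ortho to one hydroxyl and para to the other is the most activated and least hindered, so monochlorination goes to C4 (C2, between the hydroxyls, is shielded).

Step 4
Reactants: 6 4‑chloro‑5‑methylbenzene‑1,3‑diol
Product: 7 2‑chloro‑1,5‑bis(methoxymethoxy)‑3‑methylbenzene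
Conditions: MOMCl, i‑Pr2NEt, CH2Cl2, 0 → 20 °C
Reagents that add atoms: chloromethyl methyl ether (MOMCl), SMILES COCCl
Why: Williamson‑type O‑alkylation of both phenols; the acetals protect them against the organometallic steps and act as the directing groups for step 5.

Step 5
Reactants: 7 2‑chloro‑1,5‑bis(methoxymethoxy)‑3‑methylbenzene; 8 allyl bromide
Product: 10 4‑chloro‑1,3‑bis(methoxymethoxy)‑5‑methyl‑2‑(prop‑2‑en‑1‑yl)benzene, via aryllithium 9 (not isolated)
Conditions: n‑BuLi, THF, 0 °C; then CuBr·SMe2 (10 mol %), 8, −78 → 20 °C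
Reagents that add atoms: none
Why: Directed ortho‑metalation at the only ring C–H flanked by two OCH2OMe groups, then copper‑catalysed allylation of the aryllithium (SN2 or SN2' gives the same allyl arene).

Step 6
Reactants: 10 allyl arene Ar–CH2CH=CH2; 11 methacrolein
Product: 12 (2E)‑4‑Ar‑2‑methylbut‑2‑enal
Conditions: second‑generation Hoveyda–Grubbs catalyst RuCl2(SIMes)(=CH‑C6H4‑2‑O‑i‑Pr) (5 mol %), 1,4‑benzoquinone (10 mol %), 11 (8 equiv), CH2Cl2, 40 °C
Reagents that add atoms: none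
Why: Olefin cross‑metathesis of a terminal allyl arene with an excess of the electron‑poor 1,1‑disubstituted olefin 11, which does not homodimerise, gives the trisubstituted enal as the thermodynamically favoured E isomer.

Step 7
Reactants: 4 (4S)‑3,4‑dimethylcyclohex‑2‑en‑1‑one (1.5 equiv); 12 (2E)‑4‑Ar‑2‑methylbut‑2‑enal
Product: 13 (4S)‑3‑[(2S,3E)‑5‑Ar‑2‑hydroxy‑3‑methylpent‑3‑en‑1‑yl]‑4‑methylcyclohex‑2‑en‑1‑one
Conditions: 9‑amino‑9‑deoxy‑epi‑cinchona primary amine bearing a 6'‑[3,5‑(CF3)2C6H3NHC(S)NH] thiourea (20 mol %), 2‑FC6H4CO2H (40 mol %), toluene, 0 → 25 °C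
Reagents that add atoms: none
Why: Proposed new method: catalyst‑controlled direct vinylogous aldol addition of a 3‑methylcyclohexenone to an unactivated α‑branched enal by H‑bond‑directed dienamine catalysis — the primary amine condenses with 4 to an iminium ion, its exposed γ'‑methyl is deprotonated to the exocyclic dienamine (the tertiary C4–H is held near the nodal plane by allylic 1,2‑strain and is left alone), the thiourea binds the aldehyde C=O of 12 and presents one enantioface to the dienamine CH2 terminus in a closed assembly in which 1,2‑attack beats 1,4‑attack because the enal β‑carbon is trisubstituted, and hydrolysis releases 13 with the (S)‑carbinol fixed by the catalyst; the closest known reaction type is the aminocatalytic vinylogous aldol reaction of 3‑methylcyclohex‑2‑enone with α‑keto esters under the same bifunctional catalysis.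

Step 8
Reactants: 13 aldol adduct
Product: 14 (4S)‑3‑[(2S,3E)‑5‑Ar‑2‑(methoxymethoxy)‑3‑methylpent‑3‑en‑1‑yl]‑4‑methylcyclohex‑2‑en‑1‑one
Conditions: MOMCl, i‑Pr2NEt, CH2Cl2, 0 → 40 °C
Reagents that add atoms: chloromethyl methyl ether (MOMCl), SMILES COCCl
Why: Acetalisation (MOM ether) of the secondary alcohol removes the acidic proton before the cuprate step and lets all three protecting groups fall in one operation later.

Step 9
Reactants: 14 MOM‑protected enone
Product: 16 (2R,3S,4S)‑3‑[(2S,3E)‑5‑Ar‑2‑(methoxymethoxy)‑3‑methylpent‑3‑en‑1‑yl]‑2,3,4‑trimethylcyclohexan‑1‑one, via lithium enolate 15 (not isolated)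
Conditions: Me2CuLi (3 equiv), Et2O/THF, −78 → −20 °C; then MeI (10 equiv), DMPU, −20 → 0 °C
Reagents that add atoms: lithium dimethylcuprate Me2CuLi, SMILES [Li+].C[Cu-]C; iodomethane MeI, SMILES CI
Why: Tandem conjugate addition–enolate alkylation: the cuprate adds axially to C3 anti to the pseudoaxial C4 methyl (allylic 1,2‑strain), so the new methyl is trans to C4‑Me and C3 is S, and the enolate is then methylated at C2 anti to the now axial C3 side chain in the half‑chair that has C4‑Me equatorial (the other half‑chair would put MeI syn‑axial to C4‑Me), giving 2R as the kinetic epimer.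

Step 10
Reactants: 16 tris‑MOM ketone
Product: 17 (2R,3S,4S)‑3‑[(2S,3E)‑5‑(3‑chloro‑2,6‑dihydroxy‑4‑methylphenyl)‑2‑hydroxy‑3‑methylpent‑3‑en‑1‑yl]‑2,3,4‑trimethylcyclohexan‑1‑one
Conditions: ZnBr2, n‑PrSH, CH2Cl2, 0 °C, 10 min
Reagents that add atoms: none
Why: Lewis acid/thiol cleavage of the three formaldehyde acetals (the thiol traps the methoxymethyl cation) is complete within minutes at 0 °C, fast enough to spare the allylic alcohol, the prenyl‑type phenol and the epimerisable C2.

Step 11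
Reactants: 17 resorcinol triol
Product: 18 target, 5‑chloro‑2‑hydroxy‑3‑{(2E,4S)‑4‑hydroxy‑3‑methyl‑5‑[(1S,2R,6S)‑1,2,6‑trimethyl‑3‑oxocyclohexyl]pent‑2‑en‑1‑yl}‑6‑methylcyclohexa‑2,5‑diene‑1,4‑dione
Conditions: (KSO3)2NO (2.5 equiv), KH2PO4 buffer (pH 6), acetone/H2O, 0 → 20 °C
Reagents that add atoms: dipotassium nitrosodisulfonate (KSO3)2NO, SMILES [K+].[K+].[O]N(S(=O)(=O)[O-])S(=O)(=O)[O-]
Why: Teuber oxidation: the nitroxyl radical converts the resorcinol, whose only free ring position is para to one hydroxyl, into the 2‑hydroxy‑1,4‑benzoquinone at pH 6, where neither the secondary alcohol nor C2 is touched.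

**Compound list**

1 | 3,4‑dimethylanisole (4‑methoxy‑1,2‑dimethylbenzene) | COc1ccc(C)c(C)c1 | starting material
2 | 1‑methoxy‑4,5‑dimethylcyclohexa‑1,4‑diene (Birch diene, not isolated) | COC1=CCC(C)=C(C)C1 | intermediate
3 | 3,4‑dimethylcyclohex‑3‑en‑1‑one | O=C1CCC(C)=C(C)C1 | intermediate
4 | (4S)‑3,4‑dimethylcyclohex‑2‑en‑1‑one | O=C1C=C(C)[C@@H](C)CC1 | intermediate
5 | orcinol (5‑methylbenzene‑1,3‑diol) | Cc1cc(O)cc(O)c1 | starting material
6 | 4‑chloro‑5‑methylbenzene‑1,3‑diol | Cc1cc(O)cc(O)c1Cl | intermediate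
7 | 2‑chloro‑1,5‑bis(methoxymethoxy)‑3‑methylbenzene | Cc1cc(OCOC)cc(OCOC)c1Cl | intermediate
8 | allyl bromide (3‑bromoprop‑1‑ene) | C=CCBr | starting material
9 | [3‑chloro‑2,6‑bis(methoxymethoxy)‑4‑methylphenyl]lithium (aryllithium, not isolated) | [Li]c1c(OCOC)cc(C)c(Cl)c1OCOC | intermediate
10 | 4‑chloro‑1,3‑bis(methoxymethoxy)‑5‑methyl‑2‑(prop‑2‑en‑1‑yl)benzene | C=CCc1c(OCOC)cc(C)c(Cl)c1OCOC | intermediate
11 | methacrolein (2‑methylprop‑2‑enal) | CC(=C)C=O | starting material
12 | (2E)‑4‑[3‑chloro‑2,6‑bis(methoxymethoxy)‑4‑methylphenyl]‑2‑methylbut‑2‑enal | COCOc1cc(C)c(Cl)c(OCOC)c1C/C=C(\C)C=O | intermediate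
13 | (4S)‑3‑{(2S,3E)‑5‑[3‑chloro‑2,6‑bis(methoxymethoxy)‑4‑methylphenyl]‑2‑hydroxy‑3‑methylpent‑3‑en‑1‑yl}‑4‑methylcyclohex‑2‑en‑1‑one | COCOc1cc(C)c(Cl)c(OCOC)c1C/C=C(\C)[C@@H](O)CC1=CC(=O)CC[C@@H]1C | intermediate
14 | (4S)‑3‑{(2S,3E)‑5‑[3‑chloro‑2,6‑bis(methoxymethoxy)‑4‑methylphenyl]‑2‑(methoxymethoxy)‑3‑methylpent‑3‑en‑1‑yl}‑4‑methylcyclohex‑2‑en‑1‑one | COCOc1cc(C)c(Cl)c(OCOC)c1C/C=C(\C)[C@@H](OCOC)CC1=CC(=O)CC[C@@H]1C | intermediate
15 | lithium (3S,4S)‑3‑{(2S,3E)‑5‑[3‑chloro‑2,6‑bis(methoxymethoxy)‑4‑methylphenyl]‑2‑(methoxymethoxy)‑3‑methylpent‑3‑en‑1‑yl}‑3,4‑dimethylcyclohex‑1‑en‑1‑olate (not isolated) | COCOc1cc(C)c(Cl)c(OCOC)c1C/C=C(\C)[C@@H](OCOC)C[C@@]1(C)[C@@H](C)CCC([O-])=C1.[Li+] | intermediate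
16 | (2R,3S,4S)‑3‑{(2S,3E)‑5‑[3‑chloro‑2,6‑bis(methoxymethoxy)‑4‑methylphenyl]‑2‑(methoxymethoxy)‑3‑methylpent‑3‑en‑1‑yl}‑2,3,4‑trimethylcyclohexan‑1‑one | COCOc1cc(C)c(Cl)c(OCOC)c1C/C=C(\C)[C@@H](OCOC)C[C@@]1(C)[C@@H](C)CCC(=O)[C@@H]1C | intermediate
17 | (2R,3S,4S)‑3‑[(2S,3E)‑5‑(3‑chloro‑2,6‑dihydroxy‑4‑methylphenyl)‑2‑hydroxy‑3‑methylpent‑3‑en‑1‑yl]‑2,3,4‑trimethylcyclohexan‑1‑one | Cc1cc(O)c(C/C=C(\C)[C@@H](O)C[C@@]2(C)[C@@H](C)CCC(=O)[C@@H]2C)c(O)c1Cl | intermediate
18 | 5‑chloro‑2‑hydroxy‑3‑{(2E,4S)‑4‑hydroxy‑3‑methyl‑5‑[(1S,2R,6S)‑1,2,6‑trimethyl‑3‑oxocyclohexyl]pent‑2‑en‑1‑yl}‑6‑methylcyclohexa‑2,5‑diene‑1,4‑dione | CC1=C(Cl)C(=O)C(C/C=C(\C)[C@@H](O)C[C@@]2(C)[C@@H](C)CCC(=O)[C@@H]2C)=C(O)C1=O | target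

**Count and risks**

Total step count: 11. Longest linear sequence: 9 steps (5 → 6 → 7 → 10 → 12 → 13 → 14 → 16 → 17 → 18).

Step 7 (the proposed new step) is the most likely to fail. An enal is a much weaker electrophile than the α‑keto esters known to work, and the adduct can dehydrate to a conjugated trienone. The enal can also be drawn into its own iminium/dienamine chemistry, C4 can erode by reversible γ‑deprotonation, and the catalyst needed for the (S)‑carbinol may be mismatched with the C4 methyl. The fallback uses known chemistry, sets out from 4 and 12 and comes back at 13. Both carbonyl partners are complexed with the bulky aluminium tris(2,6‑diphenylphenoxide), Al(OC6H3Ph2‑2,6)3, in toluene at −78 °C and the exposed γ'‑methyl of 4 is deprotonated with LiN(i‑Pr)2 (Yamamoto‑type directed vinylogous aldol). This gives 13 without catalyst control together with its carbinol epimer, (4S)‑3‑[(2R,3E)‑5‑Ar‑2‑hydroxy‑3‑methylpent‑3‑en‑1‑yl]‑4‑methylcyclohex‑2‑en‑1‑one F4. The two diastereomers are separated on silica. F4 is recycled by Mitsunobu inversion (4‑nitrobenzoic acid, PPh3, DIAD) to the (2S)‑4‑nitrobenzoate of 13 F5, and K2CO3/MeOH methanolysis of F5 gives 13.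

Step 2 may give incomplete conversion or low ee, because the β,γ‑olefin of 3 is tetrasubstituted and the conjugated product is only moderately favoured, so reverse proton transfer can erode C4. The fallback sets out from 3 and comes back at 4. DBU in CH2Cl2 isomerises 3 to racemic 3,4‑dimethylcyclohex‑2‑en‑1‑one F1. Catalyst‑controlled CBS reduction (catecholborane, (S)‑2‑methyl‑CBS‑oxazaborolidine 10 mol %, −78 °C) then fixes C1, expected as R, in both C4 series. The racemate thus becomes two diastereomeric allylic alcohols, (1R,4S)‑3,4‑dimethylcyclohex‑2‑en‑1‑ol F2 and (1R,4R)‑3,4‑dimethylcyclohex‑2‑en‑1‑ol F3. These are separated by chromatography and F2 is oxidised with MnO2 to 4 (at most half of the material).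

Step 9 has to build a quaternary carbon next to two branched centres and then C‑methylate a hindered copper‑containing enolate in the same flask. Slow addition, proton transfer or over‑alkylation are possible. The 2R epimer is kinetic and, by a rough conformational estimate, probably the less stable one, so it cannot be corrected by equilibration and must not see base afterwards. The fallback sets out from 14 and comes back at 15 and hence 16, and separates the two bond formations. Me2CuLi with TMSCl in THF at −78 °C (silyl‑accelerated conjugate addition) gives the isolable silyl enol ether, trimethyl{[(3S,4S)‑3‑[(2S,3E)‑5‑Ar‑2‑(methoxymethoxy)‑3‑methylpent‑3‑en‑1‑yl]‑3,4‑dimethylcyclohex‑1‑en‑1‑yl]oxy}silane F6. After purification, MeLi in THF at 0 °C cleaves the O–Si bond of F6 to the copper‑free, regiodefined lithium enolate 15, which is methylated with MeI/DMPU at −78 → −20 °C to 16.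

**Further compounds**

F1 | step 2 | racemic 3,4‑dimethylcyclohex‑2‑en‑1‑one | O=C1C=C(C)C(C)CC1
F2 | step 2 | (1R,4S)‑3,4‑dimethylcyclohex‑2‑en‑1‑ol | O[C@H]1C=C(C)[C@@H](C)CC1
F3 | step 2 | (1R,4R)‑3,4‑dimethylcyclohex‑2‑en‑1‑ol | O[C@H]1C=C(C)[C@H](C)CC1
F4 | step 7 | (4S)‑3‑{(2R,3E)‑5‑[3‑chloro‑2,6‑bis(methoxymethoxy)‑4‑methylphenyl]‑2‑hydroxy‑3‑methylpent‑3‑en‑1‑yl}‑4‑methylcyclohex‑2‑en‑1‑one | COCOc1cc(C)c(Cl)c(OCOC)c1C/C=C(\C)[C@H](O)CC1=CC(=O)CC[C@@H]1C
F5 | step 7 | (2S,3E)‑5‑[3‑chloro‑2,6‑bis(methoxymethoxy)‑4‑methylphenyl]‑3‑methyl‑1‑[(6S)‑6‑methyl‑3‑oxocyclohex‑1‑en‑1‑yl]pent‑3‑en‑2‑yl 4‑nitrobenzoate | COCOc1cc(C)c(Cl)c(OCOC)c1C/C=C(\C)[C@@H](OC(=O)c2ccc(cc2)[N+](=O)[O-])CC1=CC(=O)CC[C@@H]1C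
F6 | step 9 | trimethyl{[(3S,4S)‑3‑{(2S,3E)‑5‑[3‑chloro‑2,6‑bis(methoxymethoxy)‑4‑methylphenyl]‑2‑(methoxymethoxy)‑3‑methylpent‑3‑en‑1‑yl}‑3,4‑dimethylcyclohex‑1‑en‑1‑yl]oxy}silane | COCOc1cc(C)c(Cl)c(OCOC)c1C/C=C(\C)[C@@H](OCOC)C[C@@]1(C)[C@@H](C)CCC(O[Si](C)(C)C)=C1
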